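- teal: substrate 0.012 M; partner 0.0240 M; time 2.0 d
- ochre: substrate 0.012 M; partner 0.0360 M; time 2.0 d

- part of the substrate that has reacted at the end, teal
- part of the substrate that has reacted at the end, ochre
- what raising the concentration of partner from its lowest to its highest value here does to the part of the substrate that has reacted (changes below 5 percentage points count as none) (no change / it rises / it falls)

- for released group the idle adduct and crystals are counted in
- as a solid, counted per litre of solution: crystals
- run time (teal): 2.0 d

    partner + first product → bis adduct + released group (k1 = 180 L mol⁻¹ h⁻¹)
    substrate + partner → first product + released group (k2 = 110 L mol⁻¹ h⁻¹)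
    substrate → decomposition product (k3 = 6.2 × 10⁻⁵ h⁻¹)
    partner + released group ⇌ idle adduct, settled at all times (K4 = 780 L mol⁻¹)
    partner + bis adduct → tris adduct + released group (k5 = 370 L mol⁻¹ h⁻¹)
    crystals ⇌ released group, rate k6*(cs6 - [released group]) while solid is left; crystals form when [released group] > cs6 (cs6 = 7.2 mM, k6 = 13 h⁻¹)

**Starting rate.** Begin with the rate. At the charge, I gave teal's substrate a rate of 2.64 h⁻¹ per unit of substrate, which is one decade in 0.872 h.

**The brakes.** In my reckoning, once crystals held the released group at its solubility, idle adduct cut free partner, and with it this rate, by a factor 6.62, or 0.821 decades. Yet teal's stretched half-life of substrate, with partner as charged, of 1.74 h was still shorter than the run. Substrate's half-life by decomposition was far longer than by partner, so I set that step aside. Substrate, first product and bis adduct each react at a rate proportional to [partner], so [partner] cancels in the rate of partner use over the rate of substrate loss: this brake stretches the clock and leaves the cost unchanged.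

**Partner bill.** Per unit of partner, I had first product reacting 1.64 times as fast as substrate and bis adduct 3.36 times as fast (selectivity factors). With 16.7 % of the substrate left, that gave 17.8 % as first product and 10.3 % as bis adduct, so I reckoned 2.04 equivalents spent. This is the partner bill, the equivalents of partner spent by the time a given part of the substrate is left. Teal's charge is 2.00 equivalents, so partner is its limiting reagent. At that point each substrate lost cost 4.83 partner, which moved my stop for teal to 17.5 % left, or 82.5 % reacted.

**Ochre's tail.** Ochre's 3.00 equivalents cover the full bill of 3, so I reckoned a slowing tail. In ochre I took unspent partner, idle adduct counted in, to follow substrate, 7.23 equivalents per substrate left, and 6.62 divided that to give free partner. This left ochre 1.44 % of its substrate by my reckoning, or 98.6 % reacted, a rise of 16 percentage points over teal.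

**The forecast.** It gave 82.6 % (81.5 % to 83.5 %) for teal and 98.4 % (97.8 % to 98.9 %) for ochre, with the trend: it rises. Of teal it said “the later substitutions are faster than the first”. Its figures differ from my 82.5 % and 98.6 %.

**The result.** Teal reached 82.5 % reacted and ochre 98.5 %, so the trend with more partner was: it rises, by 16 points.

**Second flask.** Teal ended with 0 % of its partner free and 17 % of its substrate, the bill of 2.04 at 16.7 % left standing above its charge. The neighbour of teal with 0.020 M of substrate had 1.20 equivalents of partner. At 37.5 % left I reckoned its bill at 1.20. That neighbour ended with 38 % of its substrate left, 62.5 % reacted.

The numbers come from no measurement; the run is a simulation.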